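**Strategy.** The cyclohexene is cut at the two bonds that flank its CH2–CH2 unit. The methyl-bearing alkene carbon and the quaternary C(Me)(styryl) carbon, which sit 1,4 across that ring, then become C6 and C3 of 3,6-dimethyl-2-pyrone. A Diels–Alder reaction of this pyrone with phenyl vinyl sulfone (an ethylene equivalent) closes the carbocycle and leaves a lactone bridge that is absent from the target; the bridge holds the ring oxygen and the future styryl carbon cis. After resolution, the bridge is opened to a tertiary allylic alcohol, and a Johnson–Claisen rearrangement relays the face of its oxygen to the neighbouring CH and moves the alkene into place. Aldol/lactonisation and a Heck reaction add the two coumarins.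

Key step: step 3

Assumption: no catalytic asymmetric Diels–Alder reaction of a 3,6-dialkyl-2-pyrone with an ethylene equivalent is established, so the key step fixes only the relative configuration and the absolute configuration is secured by resolving lactone 6.

Step 1
Reactants: 1 4-hydroxy-3,6-dimethyl-2H-pyran-2-one
Product: 2 3,6-dimethyl-2-oxo-2H-pyran-4-yl trifluoromethanesulfonate
Conditions: Tf2O, Et3N, CH2Cl2, −78 to 0 °C
Reagents that add atoms: trifluoromethanesulfonic anhydride, O=S(=O)(OS(=O)(=O)C(F)(F)F)C(F)(F)F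
Why: O-sulfonylation of the acidic vinylogous carboxylic acid should be clean because the 4-OH is the only nucleophilic site.

Step 2
Reactants: 2 3,6-dimethyl-2-oxo-2H-pyran-4-yl trifluoromethanesulfonate
Product: 3 3,6-dimethyl-2H-pyran-2-one
Conditions: Pd(OAc)2 (5 mol %), dppf (6 mol %), HCO2H, Et3N, DMF, 60 °C
Reagents that add atoms: none
Why: Palladium-catalysed formate reduction of an enol triflate (oxidative addition to zerovalent palladium, formate exchange, loss of CO2, C–H reductive elimination) should replace the activated 4-OTf by H without touching the pyrone.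

Step 3
Reactants: 3 3,6-dimethyl-2H-pyran-2-one; 4 phenyl vinyl sulfone
Product: 5 rac-(1R,4S,8R)-1,4-dimethyl-8-(phenylsulfonyl)-2-oxabicyclo[2.2.2]oct-5-en-3-one (8-endo sulfone, syn to the C5=C6 bridge; the 8-exo epimer forms beside it and is carried on)
Conditions: PhMe, BHT (cat.), 110 °C, sealed tube
Reagents that add atoms: none
Why: Thermal normal-demand Diels–Alder reaction in which C3–C6 of the pyrone is the diene and the vinyl sulfone the dienophile, the closest known type being the cycloadditions of 2-pyrones with acrylates and vinyl sulfones that give isolable 2-oxabicyclo[2.2.2]oct-5-en-3-ones below the temperature of CO2 loss; the sulfone stands in for ethylene, which is too poor a dienophile for an unactivated pyrone. The carbocycle is closed by a concerted, suprafacial [4+2] cycloaddition that makes the CH2–C(Me)(O) bond and the CH(SO2Ph)–C(Me)(C=O) bond together, the pyrone lactone becoming the third bridge. Both bridgehead stereocentres are set here and their relative configuration is fixed by that bridge, since the lactone oxygen and the lactone carbonyl carbon must lie cis on the new six-membered ring; the product is racemic. The sulfone-bearing centre (endo favoured by secondary overlap) does not matter because it is erased in step 4. The selectivity needed is regiochemical, sulfone next to the carbonyl-bearing bridgehead, so that step 4 cannot expel a β-acyloxy group; the larger HOMO coefficient at pyrone C6, the terminus remote from the carbonyl, pairs with the CH2 end of the dienophile and should secure it, as in the usual adducts of 2-pyrones with monosubstituted alkenes.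

Step 4
Reactants: 5 rac-(1R,4S,8R)-1,4-dimethyl-8-(phenylsulfonyl)-2-oxabicyclo[2.2.2]oct-5-en-3-one
Product: 6 rac-1,4-dimethyl-2-oxabicyclo[2.2.2]oct-5-en-3-one
Conditions: 6% Na/Hg, Na2HPO4, MeOH–THF, −20 °C
Reagents that add atoms: none
Why: Reductive desulfonylation (electron transfer, C–S cleavage, further reduction, protonation by MeOH) should remove the activating group from both C8 epimers while the buffer keeps the lactone closed, so the sulfone serves as a traceless handle for ethylene.

Step 5
Reactants: 6 rac-1,4-dimethyl-2-oxabicyclo[2.2.2]oct-5-en-3-one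
Product: 7 (1R,4S)-1,4-dimethyl-2-oxabicyclo[2.2.2]oct-5-en-3-one
Conditions: preparative SFC on a chiral stationary phase (amylose tris(3,5-dimethylphenylcarbamate)), CO2/MeOH
Reagents that add atoms: none
Why: Resolution by chromatography on a chiral phase should deliver the (1R,4S) enantiomer, whose quaternary bridgehead C4 becomes the C(Me)(styryl) centre of the target; no stereocentre is made here.

Step 6
Reactants: 7 (1R,4S)-1,4-dimethyl-2-oxabicyclo[2.2.2]oct-5-en-3-one
Product: 8 (1R,4S)-1,4-dimethyl-2-oxabicyclo[2.2.2]oct-5-en-3-ol (both C3 epimers)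
Conditions: i-Bu2AlH (1.1 equiv), CH2Cl2, −78 °C; aqueous sodium potassium tartrate
Reagents that add atoms: none
Why: Partial reduction of a lactone by i-Bu2AlH should stop at the bridged lactol because the tetrahedral aluminium hemiacetal is stable at −78 °C.

Step 7
Reactants: 8 (1R,4S)-1,4-dimethyl-2-oxabicyclo[2.2.2]oct-5-en-3-ol
Product: 10 (1R,4R)-4-ethenyl-1,4-dimethylcyclohex-2-en-1-ol (OH and vinyl cis), via hydroxy aldehyde 9 (not isolated)
Conditions: Ph3PCH3Br, KOt-Bu, THF, 0 °C to reflux
Reagents that add atoms: methylenetriphenylphosphorane, C=P(c1ccccc1)(c1ccccc1)c1ccccc1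
Why: Wittig methylenation of the open hydroxy aldehyde in equilibrium with the lactol should turn the former lactone carbon into the vinyl CH and free the tertiary allylic alcohol, which stays cis to the vinyl group because neither stereocentre is touched.

Step 8
Reactants: 10 (1R,4R)-4-ethenyl-1,4-dimethylcyclohex-2-en-1-ol
Product: 12 ethyl 2-[(1R,6R)-6-ethenyl-3,6-dimethylcyclohex-2-en-1-yl]acetate, via ketene acetal 11 (not isolated)
Conditions: MeC(OEt)3, EtCO2H (cat.), 140 °C, EtOH distilled off
Reagents that add atoms: triethyl orthoacetate, CC(OCC)(OCC)OCC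
Why: Johnson–Claisen rearrangement, in which orthoester exchange and loss of EtOH give the allyl ketene acetal and its [3,3] shift is suprafacial on the ring, so the new C–C bond at the ring CH forms on the face that carried the oxygen (cis to the vinyl group), which sets the (1R) centre and moves the alkene to the methyl-bearing carbon.

Step 9
Reactants: 13 2,4-dihydroxy-3-methoxybenzaldehyde
Product: 14 3-methoxy-2,4-bis(methoxymethoxy)benzaldehyde
Conditions: MOMCl, i-Pr2NEt, CH2Cl2, 0 °C to reflux
Reagents that add atoms: chloromethyl methyl ether, COCCl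
Why: O-alkylation caps both phenols as MOM ethers so that the aldehyde stays electrophilic toward an ester enolate and the groups fall off under the acid of the last step.

Step 10
Reactants: 12 ethyl 2-[(1R,6R)-6-ethenyl-3,6-dimethylcyclohex-2-en-1-yl]acetate; 14 3-methoxy-2,4-bis(methoxymethoxy)benzaldehyde
Product: 16 ethyl 2-[(1S,6R)-6-ethenyl-3,6-dimethylcyclohex-2-en-1-yl]-3-hydroxy-3-[3-methoxy-2,4-bis(methoxymethoxy)phenyl]propanoate (mixture at the two new centres), via lithium enolate 15 (not isolated)
Conditions: LiN(i-Pr)2, THF, −78 °C; then 14; NH4Cl (aq)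
Reagents that add atoms: none
Why: Aldol addition of the lithium ester enolate to a non-enolisable aryl aldehyde should join the future coumarin C3 and C4, and the two new stereocentres need no control because step 15 destroys them.

Step 11
Reactants: 13 2,4-dihydroxy-3-methoxybenzaldehyde
Product: 18 7-hydroxy-8-methoxy-2H-chromen-2-one, via cinnamate ester 17 (not isolated)
Conditions: Ph3P=CHCO2Et, PhNEt2, 210 °C
Reagents that add atoms: ethyl (triphenylphosphoranylidene)acetate, CCOC(=O)C=P(c1ccccc1)(c1ccccc1)c1ccccc1
Why: Wittig olefination followed by thermal E-to-Z isomerisation and lactonisation is the standard route from a salicylaldehyde to a 3,4-unsubstituted coumarin.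

Step 12
Reactants: 18 7-hydroxy-8-methoxy-2H-chromen-2-one
Product: 19 8-methoxy-7-(methoxymethoxy)-2H-chromen-2-one
Conditions: MOMCl, i-Pr2NEt, CH2Cl2, 0 °C to rt
Reagents that add atoms: chloromethyl methyl ether, COCCl
Why: O-alkylation of the only phenol prevents ring bromination through the phenoxide and matches the protecting group of fragment 14.

Step 13
Reactants: 19 8-methoxy-7-(methoxymethoxy)-2H-chromen-2-one
Product: 20 3-bromo-8-methoxy-7-(methoxymethoxy)-2H-chromen-2-one
Conditions: NBS, MeCN, 0 °C to rt, dark
Reagents that add atoms: N-bromosuccinimide, O=C1CCC(=O)N1Br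
Why: Electrophilic bromination of a 7-alkoxycoumarin should occur at C3, the nucleophilic end of the push–pull alkene conjugated with the 7-oxygen, by attack of bromine and loss of the proton.

Step 14
Reactants: 16 aldol adduct; 20 3-bromo-8-methoxy-7-(methoxymethoxy)-2H-chromen-2-one
Product: 21 ethyl 2-[(1S,6R)-3,6-dimethyl-6-{(E)-2-[8-methoxy-7-(methoxymethoxy)-2-oxo-2H-chromen-3-yl]ethenyl}cyclohex-2-en-1-yl]-3-hydroxy-3-[3-methoxy-2,4-bis(methoxymethoxy)phenyl]propanoate
Conditions: Pd(OAc)2 (5 mol %), P(o-tol)3 (12 mol %), Et3N, DMF, 90 °C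
Reagents that add atoms: none
Why: Mizoroki–Heck reaction, in which the 3-coumarinyl palladium species adds to the unhindered CH2 end of the vinyl group and syn β-hydride elimination, possible only toward the former vinyl CH because the next carbon is quaternary, should give the E alkene.

Step 15
Reactants: 21 Heck product
Product: 24 7-hydroxy-3-[(E)-2-[(1R,2R)-2-(7-hydroxy-8-methoxy-2-oxo-2H-chromen-3-yl)-1,4-dimethylcyclohex-3-en-1-yl]ethenyl]-8-methoxy-2H-chromen-2-one, via triphenol hydroxy ester 22 (not isolated), via hydroxylactone 23 (not isolated)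
Conditions: HCl (1.25 M in MeOH), THF, 45 °C
Reagents that add atoms: none
Why: Acid removes the three MOM groups, the freed ortho-phenol lactonises onto the ethyl ester and the doubly activated benzylic alcohol is lost by E1 dehydration to the conjugated coumarin, so one operation should complete the second coumarin and free both phenols without touching the two stereocentres.

**Compound list**

1 | 4-hydroxy-3,6-dimethyl-2H-pyran-2-one | CC1=CC(O)=C(C)C(=O)O1 | starting material
2 | 3,6-dimethyl-2-oxo-2H-pyran-4-yl trifluoromethanesulfonate | CC1=CC(OS(=O)(=O)C(F)(F)F)=C(C)C(=O)O1 | intermediate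
3 | 3,6-dimethyl-2H-pyran-2-one | CC1=CC=C(C)C(=O)O1 | intermediate
4 | phenyl vinyl sulfone | C=CS(=O)(=O)c1ccccc1 | starting material
5 | rac-(1R,4S,8R)-1,4-dimethyl-8-(phenylsulfonyl)-2-oxabicyclo[2.2.2]oct-5-en-3-one (racemic; enantiomer drawn is the one later carried on) | O=C1O[C@]2(C)C[C@@H](S(=O)(=O)c3ccccc3)[C@@]1(C)C=C2 | intermediate
6 | rac-1,4-dimethyl-2-oxabicyclo[2.2.2]oct-5-en-3-one (racemate) | O=C1OC2(C)CCC1(C)C=C2 | intermediate
7 | (1R,4S)-1,4-dimethyl-2-oxabicyclo[2.2.2]oct-5-en-3-one | O=C1O[C@]2(C)CC[C@@]1(C)C=C2 | intermediate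
8 | (1R,4S)-1,4-dimethyl-2-oxabicyclo[2.2.2]oct-5-en-3-ol (both C3 epimers) | OC1O[C@]2(C)CC[C@@]1(C)C=C2 | intermediate
9 | (1S,4R)-4-hydroxy-1,4-dimethylcyclohex-2-ene-1-carbaldehyde | O=C[C@@]1(C)CC[C@@](C)(O)C=C1 | intermediate
10 | (1R,4R)-4-ethenyl-1,4-dimethylcyclohex-2-en-1-ol | C=C[C@@]1(C)CC[C@@](C)(O)C=C1 | intermediate
11 | 1-ethoxyethenyl ether of 10 (allyl ketene acetal) | C=C[C@@]1(C)CC[C@@](C)(OC(=C)OCC)C=C1 | intermediate
12 | ethyl 2-[(1R,6R)-6-ethenyl-3,6-dimethylcyclohex-2-en-1-yl]acetate | C=C[C@@]1(C)CCC(C)=C[C@H]1CC(=O)OCC | intermediate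
13 | 2,4-dihydroxy-3-methoxybenzaldehyde | COc1c(O)ccc(C=O)c1O | starting material
14 | 3-methoxy-2,4-bis(methoxymethoxy)benzaldehyde | COCOc1ccc(C=O)c(OCOC)c1OC | intermediate
15 | lithium enolate of 12 | [Li+].C=C[C@@]1(C)CCC(C)=C[C@H]1C=C([O-])OCC | intermediate
16 | ethyl 2-[(1S,6R)-6-ethenyl-3,6-dimethylcyclohex-2-en-1-yl]-3-hydroxy-3-[3-methoxy-2,4-bis(methoxymethoxy)phenyl]propanoate | C=C[C@@]1(C)CCC(C)=C[C@H]1C(C(=O)OCC)C(O)c1ccc(OCOC)c(OC)c1OCOC | intermediate
17 | ethyl (E)-3-(2,4-dihydroxy-3-methoxyphenyl)prop-2-enoate | CCOC(=O)/C=C/c1ccc(O)c(OC)c1O | intermediate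
18 | 7-hydroxy-8-methoxy-2H-chromen-2-one | COc1c(O)ccc2ccc(=O)oc12 | intermediate
19 | 8-methoxy-7-(methoxymethoxy)-2H-chromen-2-one | COCOc1ccc2ccc(=O)oc2c1OC | intermediate
20 | 3-bromo-8-methoxy-7-(methoxymethoxy)-2H-chromen-2-one | COCOc1ccc2cc(Br)c(=O)oc2c1OC | intermediate
21 | ethyl 2-[(1S,6R)-3,6-dimethyl-6-{(E)-2-[8-methoxy-7-(methoxymethoxy)-2-oxo-2H-chromen-3-yl]ethenyl}cyclohex-2-en-1-yl]-3-hydroxy-3-[3-methoxy-2,4-bis(methoxymethoxy)phenyl]propanoate | COCOc1ccc2cc(/C=C/[C@@]3(C)CCC(C)=C[C@H]3C(C(=O)OCC)C(O)c3ccc(OCOC)c(OC)c3OCOC)c(=O)oc2c1OC | intermediate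
22 | tris-phenol of 21 (all MOM groups removed) | COc1c(O)ccc2cc(/C=C/[C@@]3(C)CCC(C)=C[C@H]3C(C(=O)OCC)C(O)c3ccc(O)c(OC)c3O)c(=O)oc12 | intermediate
23 | 4-hydroxy-3,4-dihydrocoumarin formed by lactonisation of 22 | COc1c(O)ccc2cc(/C=C/[C@@]3(C)CCC(C)=C[C@H]3C3C(O)c4ccc(O)c(OC)c4OC3=O)c(=O)oc12 | intermediate
24 | 7-hydroxy-3-[(E)-2-[(1R,2R)-2-(7-hydroxy-8-methoxy-2-oxo-2H-chromen-3-yl)-1,4-dimethylcyclohex-3-en-1-yl]ethenyl]-8-methoxy-2H-chromen-2-one (CNP0264408.1) | COc1c(O)ccc2cc(/C=C/[C@@]3(C)CCC(C)=C[C@H]3c3cc4ccc(O)c(OC)c4oc3=O)c(=O)oc12 | target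

**Count.** Total steps: 15. Longest linear sequence: 11 steps (1 to 24 through steps 1–8, 10, 14 and 15).

**Steps most likely to fail**

Step 3. The cycloaddition of an unactivated, doubly substituted pyrone may be slow at a temperature the adduct tolerates, so that CO2 is lost by retro-[4+2]. The sulfone may also add with the reverse regiochemistry, next to the oxygen-bearing bridgehead, and then be eliminated together with the acyloxy group in step 4. Fallback: from pyrone 3, the more reactive dienophile acrylic acid (PhMe, hydroquinone, 90 °C) would give rac-1,4-dimethyl-3-oxo-2-oxabicyclo[2.2.2]oct-5-ene-8-carboxylic acid F1 together with its regio- and endo/exo isomers. Activation ((COCl)2, then sodium 2-mercaptopyridine N-oxide, DMAP) would give the O-acyl thiohydroxamate F2. Barton reductive decarboxylation (excess t-BuSH, hν) would then remove the carboxyl group by a radical path in which all isomers converge, rejoining the route at lactone 6.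

Step 8. The tertiary allylic alcohol may ionise or dehydrate under the hot, weakly acidic conditions before orthoester exchange takes place at the hindered oxygen. Fallback: from alcohol 10, acetylation (Ac2O, DMAP, Et3N) would give (1R,4R)-4-ethenyl-1,4-dimethylcyclohex-2-en-1-yl acetate F3. LiN(i-Pr)2 and Me3SiCl in THF at −78 °C would give the trimethylsilyl ketene acetal F4, which should rearrange on warming (Ireland–Claisen, same suprafacial course under basic conditions). Aqueous acid would then give 2-[(1R,6R)-6-ethenyl-3,6-dimethylcyclohex-2-en-1-yl]acetic acid F5, and esterification (EtI, K2CO3, DMF) rejoins the route at ester 12.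

Step 15. Several acid-driven events must all go to completion. The benzylic cation may be trapped by MeOH or by the nearby alkenes instead of losing a proton, dehydration before lactonisation would leave an E cinnamate that cannot close, and the acid may shift the ring alkene. Fallback: from ester 12, saponification (LiOH, THF–H2O) would give the acid F5. Esterification (EDC, DMAP) with 2-hydroxy-3-methoxy-4-(methoxymethoxy)benzaldehyde F6 (from 13 with one equivalent of MOMCl and K2CO3 in acetone, selective for the non-chelated 4-OH) would give the 2-formylaryl ester F7. Base (DBU, MeCN, 60 °C) would close the ring by intramolecular aldol condensation to the coumarin 3-[(1R,6R)-6-ethenyl-3,6-dimethylcyclohex-2-en-1-yl]-8-methoxy-7-(methoxymethoxy)-2H-chromen-2-one F8. A Heck reaction with bromide 20 under the conditions of step 14 would give the bis(methoxymethyl) ether of the target F9, and brief HCl/MeOH at room temperature would remove the two MOM groups and rejoin the route at 24.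

**Further compounds**

F1 | step 3 | rac-(1R,4R,8R)-1,4-dimethyl-3-oxo-2-oxabicyclo[2.2.2]oct-5-ene-8-carboxylic acid (endo isomer drawn) | O=C1O[C@]2(C)C[C@@H](C(=O)O)[C@@]1(C)C=C2
F2 | step 3 | 2-thioxopyridin-1(2H)-yl ester of F1 | O=C1O[C@]2(C)C[C@@H](C(=O)On3ccccc3=S)[C@@]1(C)C=C2
F3 | step 8 | (1R,4R)-4-ethenyl-1,4-dimethylcyclohex-2-en-1-yl acetate | C=C[C@@]1(C)CC[C@@](C)(OC(C)=O)C=C1
F4 | step 8 | trimethylsilyl ketene acetal of F3 | C=C[C@@]1(C)CC[C@@](C)(OC(=C)O[Si](C)(C)C)C=C1
F5 | step 8 | 2-[(1R,6R)-6-ethenyl-3,6-dimethylcyclohex-2-en-1-yl]acetic acid | C=C[C@@]1(C)CCC(C)=C[C@H]1CC(=O)O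
F6 | step 15 | 2-hydroxy-3-methoxy-4-(methoxymethoxy)benzaldehyde | COCOc1ccc(C=O)c(O)c1OC
F7 | step 15 | 2-formyl-6-methoxy-5-(methoxymethoxy)phenyl 2-[(1R,6R)-6-ethenyl-3,6-dimethylcyclohex-2-en-1-yl]acetate | C=C[C@@]1(C)CCC(C)=C[C@H]1CC(=O)Oc1c(C=O)ccc(OCOC)c1OC
F8 | step 15 | 3-[(1R,6R)-6-ethenyl-3,6-dimethylcyclohex-2-en-1-yl]-8-methoxy-7-(methoxymethoxy)-2H-chromen-2-one | C=C[C@@]1(C)CCC(C)=C[C@H]1c1cc2ccc(OCOC)c(OC)c2oc1=O
F9 | step 15 | bis(methoxymethyl) ether of 24 | COCOc1ccc2cc(/C=C/[C@@]3(C)CCC(C)=C[C@H]3c3cc4ccc(OCOC)c(OC)c4oc3=O)c(=O)oc2c1OC
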